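**Retrosynthetic overview**
1. Target ⇒ ten-membered lactone carrying C8–OH free and C9–O silylated (methacrylation and desilylation last); its ring-cis C1=C10 enoate is opened by ring-closing metathesis to an acyclic triene that already holds the α-methylene-γ-butyrolactone.
2. That lactone is cut at C6–C7 and at the lactone C–O bond: late union of a C8 enal (fragment 1) with a C11 allylic bromide (fragment 2) by CrCl2-mediated allylation and lactonisation, which sets C6 and C7.
3. Fragment 2: Brown (Z)-γ-alkoxyallylboration of 2-bromoacrolein sets the C8/C9 syn-diol with the two oxygens differentiated; then ester via the vinyllithium, ozonolysis, Morita–Baylis–Hillman reaction and SN2′ bromination.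
4. Fragment 1: acetoacetate dianion allylation, (Z)-enol phosphate, Me2CuLi, then reduction and oxidation to the (E)-enal.
5. Ring order: five-membered lactone first (in the fragment coupling), ten-membered carbocycle second (metathesis).

Assumption: positions are named by germacrane numbering (C6 lactone carbinol carbon, C7 ring-fusion carbon, C8 and C9 the two oxygenated carbons, C10 the ester-bearing alkene carbon, C1 its alkene partner, C11 the α-methylene carbon); all six starting materials are taken as commercial, 2-bromoacrolein freshly distilled.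

**Fragment 1**

Step 1
Reactants: 1 methyl acetoacetate; 2 allyl bromide
Product: 4 methyl 3-oxohept-6-enoate, via dilithium dianion 3 (not isolated)
Conditions: LiN(i-Pr)2 (2.2 equiv), THF, 0 °C; then 2, 0 °C; aq. HCl
Reagents that add atoms: none
Why: Weiler dianion alkylation, in which the more basic terminal carbanion of the acetoacetate dianion is allylated selectively and no stereocentre is formed.

Step 2
Reactants: 4 methyl 3-oxohept-6-enoate
Product: 6 methyl (2Z)-3-[(diethoxyphosphoryl)oxy]hepta-2,6-dienoate, via sodium enolate 5 (not isolated)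
Conditions: NaH, Et2O, 0 °C; then ClP(O)(OEt)2, 0 °C to rt
Reagents that add atoms: diethyl chlorophosphate, CCOP(=O)(Cl)OCC
Why: O-phosphorylation of the chelated sodium enolate in ether gives the (Z)-enol phosphate, which fixes the later alkene geometry.

Step 3
Reactants: 6 methyl (2Z)-3-[(diethoxyphosphoryl)oxy]hepta-2,6-dienoate
Product: 7 methyl (2E)-3-methylhepta-2,6-dienoate
Conditions: Me2CuLi (3 equiv), Et2O, −78 to −45 °C
Reagents that add atoms: lithium dimethylcuprate, [Li+].C[Cu-]C
Why: cuprate substitution of the enol phosphate (addition–elimination) goes with retention, so the new methyl group ends cis to the ester and the trisubstituted alkene is E.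

Step 4
Reactants: 7 methyl (2E)-3-methylhepta-2,6-dienoate
Product: 8 (2E)-3-methylhepta-2,6-dien-1-ol
Conditions: i-Bu2AlH (2.5 equiv), CH2Cl2, −78 °C; aq. KNaC4H4O6
Reagents that add atoms: none
Why: hydride reduction of the ester to the allylic alcohol leaves both alkenes untouched.

Step 5
Reactants: 8 (2E)-3-methylhepta-2,6-dien-1-ol
Product: 9 (2E)-3-methylhepta-2,6-dienal
Conditions: MnO2 (15 equiv), CH2Cl2, rt
Reagents that add atoms: none
Why: chemoselective allylic oxidation gives the enal without E/Z isomerisation.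

**Fragment 2**

Step 6
Reactants: 10 allyl methoxymethyl ether; 11 2-bromoacrolein
Product: 16 (3R,4S)-2-bromo-4-(methoxymethoxy)hexa-1,5-dien-3-ol, via allyllithium 12 (not isolated), via lithium borate 13 (not isolated), via allylborane 14 (not isolated), via borinic ester 15 (not isolated)
Conditions: 10, s-BuLi, THF, −78 °C; (+)-Ipc2BOMe [from (−)-α-pinene], −78 °C; BF3·OEt2; 11, −78 °C, 3 h; then NaOH, H2O2, 0 °C to rt
Reagents that add atoms: none
Why: Brown (Z)-γ-alkoxyallylboration through a closed chair transition state, in which the Z enol ether geometry gives the syn diol mono-ether and the isopinocampheyl groups from (−)-α-pinene select the aldehyde face that gives 3R,4S (the future C9 and C8).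

Step 7
Reactants: 16 (3R,4S)-2-bromo-4-(methoxymethoxy)hexa-1,5-dien-3-ol
Product: 17 tert-butyldimethylsilyl ether of 16
Conditions: TBSOTf, 2,6-lutidine, CH2Cl2, −78 to 0 °C
Reagents that add atoms: tert-butyldimethylsilyl trifluoromethanesulfonate, CC(C)(C)[Si](C)(C)OS(=O)(=O)C(F)(F)F
Why: silylation of the hindered secondary alcohol with the silyl triflate protects the C9 oxygen and keeps it distinct from the MOM-protected C8 oxygen.

Step 8
Reactants: 17 tert-butyldimethylsilyl ether of 16
Product: 19 methyl (3S,4S)-3-[(tert-butyldimethylsilyl)oxy]-4-(methoxymethoxy)-2-methylidenehex-5-enoate, via vinyllithium 18 (not isolated)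
Conditions: t-BuLi (2.1 equiv), Et2O, −78 °C; then cannulated into ClCO2Me (5 equiv), Et2O, −78 °C
Reagents that add atoms: methyl chloroformate, COC(Cl)=O
Why: bromine–lithium exchange on the vinyl bromide followed by C-acylation installs the C14 methyl ester without touching the two stereocentres.

Step 9
Reactants: 19 methyl (3S,4S)-3-[(tert-butyldimethylsilyl)oxy]-4-(methoxymethoxy)-2-methylidenehex-5-enoate
Product: 21 methyl (3S,4R)-3-[(tert-butyldimethylsilyl)oxy]-4-(methoxymethoxy)-2-methylidene-5-oxopentanoate, via ozonide 20 (not isolated)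
Conditions: O3, CH2Cl2, −78 °C (Sudan Red 7B end point); then Me2S, −78 °C to rt
Reagents that add atoms: ozone, [O-][O+]=O
Why: ozonolysis with reductive work-up cleaves the electron-richer monosubstituted vinyl group in preference to the electron-poor acrylate and gives the α-alkoxy aldehyde under non-epimerising conditions.

Step 10
Reactants: 21 methyl (3S,4R)-3-[(tert-butyldimethylsilyl)oxy]-4-(methoxymethoxy)-2-methylidene-5-oxopentanoate; 22 methyl acrylate
Product: 23 dimethyl (3S,4S,5RS)-3-[(tert-butyldimethylsilyl)oxy]-5-hydroxy-4-(methoxymethoxy)-2,6-dimethylideneheptanedioate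
Conditions: 22 (10 equiv), DABCO (1 equiv), MeOH (cat.), rt, 3 d
Reagents that add atoms: none
Why: Morita–Baylis–Hillman reaction of the activated α-alkoxy aldehyde, whose new carbinol centre is formed as a mixture that is irrelevant because it becomes sp2 in the next step.

Step 11
Reactants: 23 dimethyl (3S,4S,5RS)-3-[(tert-butyldimethylsilyl)oxy]-5-hydroxy-4-(methoxymethoxy)-2,6-dimethylideneheptanedioate
Product: 24 dimethyl (2Z,4S,5S)-2-(bromomethyl)-5-[(tert-butyldimethylsilyl)oxy]-4-(methoxymethoxy)-6-methylidenehept-2-enedioate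
Conditions: NBS, Me2S, CH2Cl2, 0 °C; then 23, 0 °C to rt
Reagents that add atoms: N-bromosuccinimide, O=C1CCC(=O)N1Br
Why: Corey–Kim-type activation of the allylic alcohol and SN2′ attack of bromide give the thermodynamically preferred (Z)-2-(bromomethyl)enoate from both epimers.

**Fragment union and endgame**

Step 12
Reactants: 9 (2E)-3-methylhepta-2,6-dienal; 24 dimethyl (2Z,4S,5S)-2-(bromomethyl)-5-[(tert-butyldimethylsilyl)oxy]-4-(methoxymethoxy)-6-methylidenehept-2-enedioate
Product: 26 methyl (3S,4S)-3-[(tert-butyldimethylsilyl)oxy]-4-(methoxymethoxy)-4-{(2R,3S)-2-[(1E)-2-methylhexa-1,5-dien-1-yl]-4-methylidene-5-oxooxolan-3-yl}-2-methylidenebutanoate, via hydroxy diester 25 (not isolated)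
Conditions: CrCl2 (4 equiv), THF, rt, 12 h; then p-TsOH·H2O (10 mol %), CH2Cl2, rt
Reagents that add atoms: none
Why: Nozaki–Hiyama–Kishi-type Barbier allylation in which the allylchromium reagent formed in situ reacts through a chair with C8 equatorial (anti adduct, hence the trans-lactone after lactonisation) and the aldehyde adds to C7 anti to the bulky C9 branch with the C8–H eclipsing the alkene, which is expected to set 7S and 6R.

Step 13
Reactants: 26 the acyclic triene lactone of step 12
Product: 27 methyl (3aS,4S,5S,6E,10E,11aR)-5-[(tert-butyldimethylsilyl)oxy]-4-(methoxymethoxy)-10-methyl-3-methylidene-2-oxo-2,3,3a,4,5,8,9,11a-octahydrocyclodeca[b]furan-6-carboxylate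
Conditions: second-generation Hoveyda–Grubbs catalyst [RuCl2(H2IMes)(=CH–C6H4-2-O-i-Pr)] (15 mol %), toluene (0.001 M), 80 °C
Reagents that add atoms: none
Why: ring-closing metathesis of the terminal vinyl group onto the 2-substituted acrylate is driven by loss of ethene, and the ten-membered ring strongly favours the new enoate with C2 and C9 cis (E by CIP), which is the target geometry, while the lactone methylene could only close an eight-membered ring holding a trans alkene.

Step 14
Reactants: 27 the MOM- and TBS-protected macrocycle of step 13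
Product: 29 methyl (3aR,4S,5S,6E,10E,11aR)-5-[(tert-butyldimethylsilyl)oxy]-4-hydroxy-10-methyl-3-methylidene-2-oxo-2,3,3a,4,5,8,9,11a-octahydrocyclodeca[b]furan-6-carboxylate, via bromomethyl ether 28 (not isolated)
Conditions: Me2BBr (3 equiv), CH2Cl2, −78 °C, 1 h; then sat. aq. NaHCO3, THF, 0 °C
Reagents that add atoms: none
Why: the bromoborane cleaves the acetal C–O bond of the MOM ether at low temperature and leaves the silyl ether, the esters and the lactone intact (the 3a descriptor changes only because of CIP priorities).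

Step 15
Reactants: 29 the C8 alcohol of step 14; 30 methacryloyl chloride
Product: 32 methyl (3aS,4S,5S,6E,10E,11aR)-5-hydroxy-10-methyl-3-methylidene-4-[(2-methylprop-2-enoyl)oxy]-2-oxo-2,3,3a,4,5,8,9,11a-octahydrocyclodeca[b]furan-6-carboxylate (CNP0282644.1), via silyl ether 31 (not isolated)
Conditions: 30 (3 equiv), Et3N, DMAP (0.2 equiv), CH2Cl2, 0 °C to rt; then HF·pyridine, THF, 0 °C to rt
Reagents that add atoms: none
Why: DMAP-catalysed esterification of the only free hydroxyl (C8) is followed in the same flask by fluoride cleavage of the C9 silyl ether under non-basic conditions, which avoids acyl migration to O9.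

**Compound list**

1 | methyl acetoacetate (methyl 3-oxobutanoate) | COC(=O)CC(C)=O | starting material
2 | allyl bromide (3-bromoprop-1-ene) | C=CCBr | starting material
3 | dilithium dianion of methyl acetoacetate | [Li+].[Li+].[CH2-]C(=O)[CH-]C(=O)OC | intermediate
4 | methyl 3-oxohept-6-enoate | COC(=O)CC(=O)CCC=C | intermediate
5 | sodium enolate of methyl 3-oxohept-6-enoate | [Na+].COC(=O)[CH-]C(=O)CCC=C | intermediate
6 | methyl (2Z)-3-[(diethoxyphosphoryl)oxy]hepta-2,6-dienoate | COC(=O)/C=C(\OP(=O)(OCC)OCC)CCC=C | intermediate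
7 | methyl (2E)-3-methylhepta-2,6-dienoate | COC(=O)/C=C(\C)CCC=C | intermediate
8 | (2E)-3-methylhepta-2,6-dien-1-ol | OC/C=C(\C)CCC=C | intermediate
9 | (2E)-3-methylhepta-2,6-dienal (fragment 1) | O=C/C=C(\C)CCC=C | intermediate
10 | allyl methoxymethyl ether, 3-(methoxymethoxy)prop-1-ene | C=CCOCOC | starting material
11 | 2-bromoacrolein (2-bromoprop-2-enal) | C=C(Br)C=O | starting material
12 | [(2Z)-3-(methoxymethoxy)prop-2-en-1-yl]lithium | [Li]C/C=C\OCOC | intermediate
13 | lithium methoxy[(2Z)-3-(methoxymethoxy)prop-2-en-1-yl]diisopinocampheylborate (Ipc groups as in (+)-isopinocampheol, from (−)-α-pinene) | [Li+].CO[B-](C/C=C\OCOC)([C@H]1C[C@H]2C[C@@H]([C@@H]1C)C2(C)C)[C@H]1C[C@H]2C[C@@H]([C@@H]1C)C2(C)C | intermediate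
14 | [(2Z)-3-(methoxymethoxy)prop-2-en-1-yl]diisopinocampheylborane (same Ipc groups) | COCO/C=C\CB([C@H]1C[C@H]2C[C@@H]([C@@H]1C)C2(C)C)[C@H]1C[C@H]2C[C@@H]([C@@H]1C)C2(C)C | intermediate
15 | (3R,4S)-2-bromo-4-(methoxymethoxy)hexa-1,5-dien-3-yl diisopinocampheylborinate | COCO[C@H]([C@@H](OB([C@H]1C[C@H]2C[C@@H]([C@@H]1C)C2(C)C)[C@H]1C[C@H]2C[C@@H]([C@@H]1C)C2(C)C)C(Br)=C)C=C | intermediate
16 | (3R,4S)-2-bromo-4-(methoxymethoxy)hexa-1,5-dien-3-ol | COCO[C@H]([C@@H](O)C(Br)=C)C=C | intermediate
17 | {[(3R,4S)-2-bromo-4-(methoxymethoxy)hexa-1,5-dien-3-yl]oxy}(tert-butyl)dimethylsilane | COCO[C@H]([C@@H](O[Si](C)(C)C(C)(C)C)C(Br)=C)C=C | intermediate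
18 | [(3S,4S)-3-[(tert-butyldimethylsilyl)oxy]-4-(methoxymethoxy)hexa-1,5-dien-2-yl]lithium (same spatial arrangement as 17) | COCO[C@H]([C@@H](O[Si](C)(C)C(C)(C)C)C([Li])=C)C=C | intermediate
19 | methyl (3S,4S)-3-[(tert-butyldimethylsilyl)oxy]-4-(methoxymethoxy)-2-methylidenehex-5-enoate | COCO[C@H]([C@@H](O[Si](C)(C)C(C)(C)C)C(=C)C(=O)OC)C=C | intermediate
20 | methyl (3S,4R)-3-[(tert-butyldimethylsilyl)oxy]-4-(methoxymethoxy)-2-methylidene-4-(1,2,4-trioxolan-3-yl)butanoate (both epimers at the trioxolane carbon) | COCO[C@H]([C@@H](O[Si](C)(C)C(C)(C)C)C(=C)C(=O)OC)C1OCOO1 | intermediate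
21 | methyl (3S,4R)-3-[(tert-butyldimethylsilyl)oxy]-4-(methoxymethoxy)-2-methylidene-5-oxopentanoate | COCO[C@H]([C@@H](O[Si](C)(C)C(C)(C)C)C(=C)C(=O)OC)C=O | intermediate
22 | methyl acrylate | C=CC(=O)OC | starting material
23 | dimethyl (3S,4S,5RS)-3-[(tert-butyldimethylsilyl)oxy]-5-hydroxy-4-(methoxymethoxy)-2,6-dimethylideneheptanedioate (both C5 epimers) | COCO[C@H]([C@@H](O[Si](C)(C)C(C)(C)C)C(=C)C(=O)OC)C(O)C(=C)C(=O)OC | intermediate
24 | dimethyl (2Z,4S,5S)-2-(bromomethyl)-5-[(tert-butyldimethylsilyl)oxy]-4-(methoxymethoxy)-6-methylidenehept-2-enedioate (fragment 2) | COCO[C@H]([C@@H](O[Si](C)(C)C(C)(C)C)C(=C)C(=O)OC)/C=C(\CBr)C(=O)OC | intermediate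
25 | dimethyl (3S,4S,5S)-3-[(tert-butyldimethylsilyl)oxy]-5-[(1R,2E)-1-hydroxy-3-methylhepta-2,6-dien-1-yl]-4-(methoxymethoxy)-2,6-dimethylideneheptanedioate | COCO[C@H]([C@@H](O[Si](C)(C)C(C)(C)C)C(=C)C(=O)OC)[C@H]([C@H](O)/C=C(\C)CCC=C)C(=C)C(=O)OC | intermediate
26 | methyl (3S,4S)-3-[(tert-butyldimethylsilyl)oxy]-4-(methoxymethoxy)-4-{(2R,3S)-2-[(1E)-2-methylhexa-1,5-dien-1-yl]-4-methylidene-5-oxooxolan-3-yl}-2-methylidenebutanoate | COCO[C@H]([C@@H](O[Si](C)(C)C(C)(C)C)C(=C)C(=O)OC)[C@H]1C(=C)C(=O)O[C@@H]1/C=C(\C)CCC=C | intermediate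
27 | methyl (3aS,4S,5S,6E,10E,11aR)-5-[(tert-butyldimethylsilyl)oxy]-4-(methoxymethoxy)-10-methyl-3-methylidene-2-oxo-2,3,3a,4,5,8,9,11a-octahydrocyclodeca[b]furan-6-carboxylate | COCO[C@H]1[C@H]2C(=C)C(=O)O[C@@H]2/C=C(\C)CC/C=C(/C(=O)OC)[C@@H]1O[Si](C)(C)C(C)(C)C | intermediate
28 | methyl (3aS,4S,5S,6E,10E,11aR)-4-(bromomethoxy)-5-[(tert-butyldimethylsilyl)oxy]-10-methyl-3-methylidene-2-oxo-2,3,3a,4,5,8,9,11a-octahydrocyclodeca[b]furan-6-carboxylate | BrCO[C@H]1[C@H]2C(=C)C(=O)O[C@@H]2/C=C(\C)CC/C=C(/C(=O)OC)[C@@H]1O[Si](C)(C)C(C)(C)C | intermediate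
29 | methyl (3aR,4S,5S,6E,10E,11aR)-5-[(tert-butyldimethylsilyl)oxy]-4-hydroxy-10-methyl-3-methylidene-2-oxo-2,3,3a,4,5,8,9,11a-octahydrocyclodeca[b]furan-6-carboxylate | O[C@H]1[C@H]2C(=C)C(=O)O[C@@H]2/C=C(\C)CC/C=C(/C(=O)OC)[C@@H]1O[Si](C)(C)C(C)(C)C | intermediate
30 | methacryloyl chloride (2-methylprop-2-enoyl chloride) | C=C(C)C(Cl)=O | starting material
31 | methyl (3aS,4S,5S,6E,10E,11aR)-5-[(tert-butyldimethylsilyl)oxy]-10-methyl-3-methylidene-4-[(2-methylprop-2-enoyl)oxy]-2-oxo-2,3,3a,4,5,8,9,11a-octahydrocyclodeca[b]furan-6-carboxylate | C=C(C)C(=O)O[C@H]1[C@H]2C(=C)C(=O)O[C@@H]2/C=C(\C)CC/C=C(/C(=O)OC)[C@@H]1O[Si](C)(C)C(C)(C)C | intermediate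
32 | methyl (3aS,4S,5S,6E,10E,11aR)-5-hydroxy-10-methyl-3-methylidene-4-[(2-methylprop-2-enoyl)oxy]-2-oxo-2,3,3a,4,5,8,9,11a-octahydrocyclodeca[b]furan-6-carboxylate (CNP0282644.1; germacrane numbering 6R,7S,8S,9S) | C=C(C)C(=O)O[C@H]1[C@H]2C(=C)C(=O)O[C@@H]2/C=C(\C)CC/C=C(/C(=O)OC)[C@@H]1O | target

**Totals and risks**

Total step count: 15. Longest linear sequence: 10 steps (steps 6 to 15, from 10 and 11 to 32); fragment 1 (steps 1 to 5) is made in parallel.

The three steps most likely to fail:

Step 12, because the configuration at C6 and C7 rests on substrate control by C8 alone. The facial preference is predicted from an allylic-strain model, not from a precedent on this exact bromide. Fallback: hand control to a chiral catalyst and join the same partners by the chromium-catalysed enantioselective 2-(alkoxycarbonyl)allylation (CrCl2 10 mol %, chiral 1,8-bis(oxazolinyl)carbazole ligand, Mn, Me3SiCl, i-Pr2NEt, THF, rt). The ligand then chooses the aldehyde face and the anti chair fixes C7; acid treatment again closes the lactone. This sets out from 9 and 24 and comes back at 26; no new compound is made (F0).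

Step 13, because a ten-membered ring must close onto a hindered 2-substituted acrylate and oligomers can win. Fallback: swap the two key bond formations. Aldehyde 9 (in excess) and bromide 24 are first joined by cross-metathesis (same ruthenium catalyst, CH2Cl2, 40 °C), which can only pair the terminal vinyl group of 9 with the free acrylate of 24. This gives the acyclic enoate dimethyl (2Z,4S,5S,6E)-2-(bromomethyl)-5-[(tert-butyldimethylsilyl)oxy]-4-(methoxymethoxy)-6-[(4E)-4-methyl-6-oxohex-4-en-1-ylidene]hept-2-enedioate F1. The ring is then closed by an intramolecular Nozaki–Hiyama–Kishi allylation (CrCl2, THF, 0.002 M), which sets C6 and C7 under macrocyclic control, to the carbocycle methyl (1E,5E,7R,8S,9S,10S)-10-[(tert-butyldimethylsilyl)oxy]-7-hydroxy-8-(3-methoxy-3-oxoprop-1-en-2-yl)-9-(methoxymethoxy)-5-methylcyclodeca-1,5-diene-1-carboxylate F2. F2 lactonises with p-TsOH to 27. This sets out from 9 and 24 and comes back at 27.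

Step 14, because a strong Lewis acid meets the strained macrocycle with its allylic lactone and allylic silyl ether. Fallback: deprotect before the ring is closed. Acyclic lactone 26 is treated with Me2BBr (CH2Cl2, −78 °C; then NaHCO3) and gives, through the bromomethyl ether methyl (3S,4S)-4-(bromomethoxy)-3-[(tert-butyldimethylsilyl)oxy]-4-{(2R,3S)-2-[(1E)-2-methylhexa-1,5-dien-1-yl]-4-methylidene-5-oxooxolan-3-yl}-2-methylidenebutanoate F3, the C8 alcohol methyl (3S,4S)-3-[(tert-butyldimethylsilyl)oxy]-4-hydroxy-4-{(2R,3R)-2-[(1E)-2-methylhexa-1,5-dien-1-yl]-4-methylidene-5-oxooxolan-3-yl}-2-methylidenebutanoate F4. Ring-closing metathesis of F4 (same catalyst, toluene, 80 °C) then gives 29 directly. This sets out from 26 and comes back at 29.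

**Further compounds**

F0 | step 12 | none | none
F1 | step 13 | dimethyl (2Z,4S,5S,6E)-2-(bromomethyl)-5-[(tert-butyldimethylsilyl)oxy]-4-(methoxymethoxy)-6-[(4E)-4-methyl-6-oxohex-4-en-1-ylidene]hept-2-enedioate | O=C/C=C(\C)CC/C=C(/C(=O)OC)[C@H](O[Si](C)(C)C(C)(C)C)[C@@H](OCOC)/C=C(\CBr)C(=O)OC
F2 | step 13 | methyl (1E,5E,7R,8S,9S,10S)-10-[(tert-butyldimethylsilyl)oxy]-7-hydroxy-8-(3-methoxy-3-oxoprop-1-en-2-yl)-9-(methoxymethoxy)-5-methylcyclodeca-1,5-diene-1-carboxylate | COCO[C@H]1[C@@H](C(=C)C(=O)OC)[C@H](O)/C=C(\C)CC/C=C(/C(=O)OC)[C@@H]1O[Si](C)(C)C(C)(C)C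
F3 | step 14 | methyl (3S,4S)-4-(bromomethoxy)-3-[(tert-butyldimethylsilyl)oxy]-4-{(2R,3S)-2-[(1E)-2-methylhexa-1,5-dien-1-yl]-4-methylidene-5-oxooxolan-3-yl}-2-methylidenebutanoate | BrCO[C@H]([C@@H](O[Si](C)(C)C(C)(C)C)C(=C)C(=O)OC)[C@H]1C(=C)C(=O)O[C@@H]1/C=C(\C)CCC=C
F4 | step 14 | methyl (3S,4S)-3-[(tert-butyldimethylsilyl)oxy]-4-hydroxy-4-{(2R,3R)-2-[(1E)-2-methylhexa-1,5-dien-1-yl]-4-methylidene-5-oxooxolan-3-yl}-2-methylidenebutanoate | O[C@H]([C@@H](O[Si](C)(C)C(C)(C)C)C(=C)C(=O)OC)[C@H]1C(=C)C(=O)O[C@@H]1/C=C(\C)CCC=C
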